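The whole plan rests on cutting ring C of the flavanone between C2 and C3. C3 is brought in as the carbene carbon of an aryl diazomethyl ketone (from the C4 acetyl group), and C2 as the benzylic CH2 of a bis-silylated catechol benzyl ether on O1. A chiral dirhodium carboxylate then closes ring C in one operation by diastereoselective 1,6 C–H insertion, creating the C2–C3 bond and the C2 stereocentre together. The step exploits the C2–H bond, activated both by O1 and by the electron-rich ring B. The open-chain precursor is built from phloroacetophenone; the C6 side chain arrives by Suzuki coupling of an (S)-citronellene-derived alkenylboronate ortho to the chelated C5 hydroxyl.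

Key step: step 10

Assumption: (S)-3,7-dimethylocta-1,6-diene is bought as the single enantiomer, and the catalyst enantiomer in step 10 is chosen to favour the 2S product.

**Route**

Step 1
Reactants: 1 3,4-dihydroxybenzaldehyde
Product: 2 3,4-bis(tert-butyldimethylsilyloxy)benzaldehyde
Conditions: TBSCl (2.3 equiv), imidazole, DMF, rt
Reagents that add atoms: tert-butyldimethylsilyl chloride, CC(C)(C)[Si](C)(C)Cl
Why: Imidazole-promoted O-silylation converts both catechol hydroxyls into aryl silyl ethers that keep ring B electron-rich and offer no competing O–H bond later, while the aldehyde is inert.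

Step 2
Reactants: 2 3,4-bis(tert-butyldimethylsilyloxy)benzaldehyde
Product: 3 [3,4-bis(tert-butyldimethylsilyloxy)phenyl]methanol
Conditions: NaBH4, MeOH/THF, 0 °C
Reagents that add atoms: none
Why: Chemoselective borohydride reduction of the aryl aldehyde gives the benzylic alcohol needed for etherification, and aryl silyl ethers should survive brief exposure to NaBH4 at 0 °C.

Step 3
Reactants: 4 (S)-3,7-dimethylocta-1,6-diene
Product: 6 2-[(1E,3S)-3,7-dimethylocta-1,6-dien-1-yl]-4,4,5,5-tetramethyl-1,3,2-dioxaborolane, via catecholboronate ester 5 (not isolated)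
Conditions: B-chlorocatecholborane, Pd2(dba)3 (2.5 mol %), tBuP(3,5-tBu2C6H3)2 (6 mol %), LiOTf, Cy2NMe, PhCF3, 70 °C; then pinacol, rt
Reagents that add atoms: B-chlorocatecholborane, ClB1Oc2ccccc2O1; pinacol, CC(C)(O)C(C)(C)O
Why: Boryl-Heck reaction, in which B–Cl oxidative addition to zerovalent palladium, insertion of the monosubstituted alkene with boron at the terminal carbon and β-hydride elimination should give the (E)-alkenyl catecholboronate that pinacol then transesterifies; the trisubstituted alkene does not insert and the allylic stereocentre is not involved.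

Step 4
Reactants: 7 2',4',6'-trihydroxyacetophenone
Product: 8 1-[2,6-dihydroxy-4-(triisopropylsilyloxy)phenyl]ethan-1-one
Conditions: TIPSCl (1.05 equiv), imidazole, DMF, 0 °C
Reagents that add atoms: triisopropylsilyl chloride, CC(C)[Si](Cl)(C(C)C)C(C)C
Why: Selective mono-silylation, since the para hydroxyl is the most acidic and the only one not hydrogen-bonded to the acetyl carbonyl, so the bulky chlorosilane should take it first and leave the two chelated ortho hydroxyls free.

Step 5
Reactants: 8 1-[2,6-dihydroxy-4-(triisopropylsilyloxy)phenyl]ethan-1-one; 3 [3,4-bis(tert-butyldimethylsilyloxy)phenyl]methanol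
Product: 9 1-[2-{[3,4-bis(tert-butyldimethylsilyloxy)phenyl]methoxy}-6-hydroxy-4-(triisopropylsilyloxy)phenyl]ethan-1-one
Conditions: PPh3, DIAD, THF, 0 °C → rt
Reagents that add atoms: none
Why: Mitsunobu etherification puts the future C2 carbon on the future O1, because one of the two equivalent chelated phenols displaces the activated benzylic oxyphosphonium and the remaining, now more strongly chelated, phenol should resist a second alkylation.

Step 6
Reactants: 9 1-[2-{[3,4-bis(tert-butyldimethylsilyloxy)phenyl]methoxy}-6-hydroxy-4-(triisopropylsilyloxy)phenyl]ethan-1-one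
Product: 10 1-[6-{[3,4-bis(tert-butyldimethylsilyloxy)phenyl]methoxy}-2-hydroxy-3-iodo-4-(triisopropylsilyloxy)phenyl]ethan-1-one
Conditions: NIS (1.05 equiv), DMF, 0 °C → rt, dark
Reagents that add atoms: N-iodosuccinimide, O=C1CCC(=O)N1I
Why: Electrophilic aromatic iodination should occur ortho to the only free hydroxyl, the more activated and less hindered of the two open positions of ring A, which fixes the side chain at the future C6; the silylated catechol ring is much less nucleophilic.

Step 7
Reactants: 10 1-[6-{[3,4-bis(tert-butyldimethylsilyloxy)phenyl]methoxy}-2-hydroxy-3-iodo-4-(triisopropylsilyloxy)phenyl]ethan-1-one; 6 2-[(1E,3S)-3,7-dimethylocta-1,6-dien-1-yl]-4,4,5,5-tetramethyl-1,3,2-dioxaborolane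
Product: 11 1-[6-{[3,4-bis(tert-butyldimethylsilyloxy)phenyl]methoxy}-3-[(1E,3S)-3,7-dimethylocta-1,6-dien-1-yl]-2-hydroxy-4-(triisopropylsilyloxy)phenyl]ethan-1-one
Conditions: Pd(OAc)2 (5 mol %), SPhos (10 mol %), K3PO4, THF/H2O, 50 °C
Reagents that add atoms: none
Why: Suzuki–Miyaura coupling (oxidative addition of the aryl iodide to zerovalent palladium, transmetalation, reductive elimination) should proceed with retention of the E geometry and without touching the allylic stereocentre, the biaryl phosphine tolerating the two ortho substituents.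

Step 8
Reactants: 11 1-[6-{[3,4-bis(tert-butyldimethylsilyloxy)phenyl]methoxy}-3-[(1E,3S)-3,7-dimethylocta-1,6-dien-1-yl]-2-hydroxy-4-(triisopropylsilyloxy)phenyl]ethan-1-one
Product: 12 1-[6-{[3,4-bis(tert-butyldimethylsilyloxy)phenyl]methoxy}-2-(tert-butyldimethylsilyloxy)-3-[(1E,3S)-3,7-dimethylocta-1,6-dien-1-yl]-4-(triisopropylsilyloxy)phenyl]ethan-1-one
Conditions: TBSOTf, 2,6-lutidine, CH2Cl2, −20 → 0 °C
Reagents that add atoms: tert-butyldimethylsilyl triflate, CC(C)(C)[Si](C)(C)OS(=O)(=O)C(F)(F)F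
Why: Silyl triflate silylation caps the hindered chelated hydroxyl (the future C5–OH) with a group that prevents O–H insertion and has no C–H bond within reach of the later carbenoid, and 2,6-lutidine is too weak a base to enolise the ketone appreciably.

Step 9
Reactants: 12 1-[6-{[3,4-bis(tert-butyldimethylsilyloxy)phenyl]methoxy}-2-(tert-butyldimethylsilyloxy)-3-[(1E,3S)-3,7-dimethylocta-1,6-dien-1-yl]-4-(triisopropylsilyloxy)phenyl]ethan-1-one
Product: 14 1-[6-{[3,4-bis(tert-butyldimethylsilyloxy)phenyl]methoxy}-2-(tert-butyldimethylsilyloxy)-3-[(1E,3S)-3,7-dimethylocta-1,6-dien-1-yl]-4-(triisopropylsilyloxy)phenyl]-2-diazoethan-1-one, via trifluoroacetyl diketone 13 (not isolated)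
Conditions: LiN(SiMe3)2, THF, −78 °C, then CF3CO2CH2CF3; then MsN3, Et3N, H2O, MeCN, rt
Reagents that add atoms: methanesulfonyl azide, CS(=O)(=O)N=[N+]=[N-]; 2,2,2-trifluoroethyl trifluoroacetate, O=C(OCC(F)(F)F)C(F)(F)F (its CF3CO group is carried only by 13)
Why: Detrifluoroacetylative Regitz-type diazo transfer, in which Claisen C-trifluoroacetylation of the lithium enolate activates the methyl group and mesyl azide then delivers N2 with loss of the trifluoroacetyl group, should give the diazomethyl ketone at low temperature without harming silyl ethers or alkenes.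

Step 10
Reactants: 14 1-[6-{[3,4-bis(tert-butyldimethylsilyloxy)phenyl]methoxy}-2-(tert-butyldimethylsilyloxy)-3-[(1E,3S)-3,7-dimethylocta-1,6-dien-1-yl]-4-(triisopropylsilyloxy)phenyl]-2-diazoethan-1-one
Product: 15 (2S)-2-[3,4-bis(tert-butyldimethylsilyloxy)phenyl]-5-(tert-butyldimethylsilyloxy)-6-[(1E,3S)-3,7-dimethylocta-1,6-dien-1-yl]-7-(triisopropylsilyloxy)chroman-4-one
Conditions: Rh2(PTTL)4 (1 mol %, enantiomer chosen for the 2S configuration), toluene, −20 °C → rt, slow addition of 14
Reagents that add atoms: none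
Why: Loss of N2 at the dirhodium tetrakis[N-phthaloyl-tert-leucinate] catalyst gives an electrophilic rhodium carbenoid at C3 that inserts into one of the two diastereotopic benzylic C–H bonds of the O1–CH2–aryl group through a three-centre, hydride-transfer-like transition state, forming the C2–C3 bond. The closest known reaction type is the dirhodium tetracarboxylate-catalysed intramolecular C–H insertion of ortho-alkoxyaryl diazo ketones to chroman-4-ones. Ring C closes in the 1,6-insertion mode, through a six-membered chair-like transition state with the aryl group of ring B pseudo-equatorial. The C2 stereocentre is set by the chiral carboxylate ligands, which distinguish the two diastereotopic hydrogens, while the remote side-chain stereocentre is untouched and exerts no control. The step needs chemoselectivity for this C–H insertion over oxonium-ylide formation, insertion elsewhere and cyclopropanation; the target C–H bond is activated twice (alpha to O1, benzylic to the electron-rich ring B), the other ortho oxygen carries a bulky silyl group with no C–H bond in reach, both alkenes are meta-disposed and beyond intramolecular reach, and slow addition suppresses intermolecular reactions.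

Step 11
Reactants: 15 (2S)-2-[3,4-bis(tert-butyldimethylsilyloxy)phenyl]-5-(tert-butyldimethylsilyloxy)-6-[(1E,3S)-3,7-dimethylocta-1,6-dien-1-yl]-7-(triisopropylsilyloxy)chroman-4-one
Product: 16 (2S)-2-(3,4-dihydroxyphenyl)-6-[(1E,3S)-3,7-dimethylocta-1,6-dien-1-yl]-5,7-dihydroxychroman-4-one
Conditions: HF·pyridine, pyridine, THF, 0 °C → rt, under argon
Reagents that add atoms: none
Why: Fluoride-mediated cleavage of all four aryl silyl ethers under pyridine-buffered, non-basic conditions should avoid phenoxide-triggered opening of ring C and leave both alkenes and both stereocentres untouched.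

**Compound list**

1 | 3,4-dihydroxybenzaldehyde | O=Cc1ccc(O)c(O)c1 | starting material
2 | 3,4-bis(tert-butyldimethylsilyloxy)benzaldehyde | O=Cc1ccc(O[Si](C)(C)C(C)(C)C)c(O[Si](C)(C)C(C)(C)C)c1 | intermediate
3 | [3,4-bis(tert-butyldimethylsilyloxy)phenyl]methanol | OCc1ccc(O[Si](C)(C)C(C)(C)C)c(O[Si](C)(C)C(C)(C)C)c1 | intermediate
4 | (S)-3,7-dimethylocta-1,6-diene | CC(C)=CCC[C@H](C)C=C | starting material
5 | 2-[(1E,3S)-3,7-dimethylocta-1,6-dien-1-yl]-1,3,2-benzodioxaborole (not isolated) | CC(C)=CCC[C@H](C)/C=C/B1Oc2ccccc2O1 | intermediate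
6 | 2-[(1E,3S)-3,7-dimethylocta-1,6-dien-1-yl]-4,4,5,5-tetramethyl-1,3,2-dioxaborolane | CC(C)=CCC[C@H](C)/C=C/B1OC(C)(C)C(C)(C)O1 | intermediate
7 | 2',4',6'-trihydroxyacetophenone | CC(=O)c1c(O)cc(O)cc1O | starting material
8 | 1-[2,6-dihydroxy-4-(triisopropylsilyloxy)phenyl]ethan-1-one | CC(=O)c1c(O)cc(O[Si](C(C)C)(C(C)C)C(C)C)cc1O | intermediate
9 | 1-[2-{[3,4-bis(tert-butyldimethylsilyloxy)phenyl]methoxy}-6-hydroxy-4-(triisopropylsilyloxy)phenyl]ethan-1-one | CC(=O)c1c(O)cc(O[Si](C(C)C)(C(C)C)C(C)C)cc1OCc1ccc(O[Si](C)(C)C(C)(C)C)c(O[Si](C)(C)C(C)(C)C)c1 | intermediate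
10 | 1-[6-{[3,4-bis(tert-butyldimethylsilyloxy)phenyl]methoxy}-2-hydroxy-3-iodo-4-(triisopropylsilyloxy)phenyl]ethan-1-one | CC(=O)c1c(O)c(I)c(O[Si](C(C)C)(C(C)C)C(C)C)cc1OCc1ccc(O[Si](C)(C)C(C)(C)C)c(O[Si](C)(C)C(C)(C)C)c1 | intermediate
11 | 1-[6-{[3,4-bis(tert-butyldimethylsilyloxy)phenyl]methoxy}-3-[(1E,3S)-3,7-dimethylocta-1,6-dien-1-yl]-2-hydroxy-4-(triisopropylsilyloxy)phenyl]ethan-1-one | CC(=O)c1c(O)c(/C=C/[C@@H](C)CCC=C(C)C)c(O[Si](C(C)C)(C(C)C)C(C)C)cc1OCc1ccc(O[Si](C)(C)C(C)(C)C)c(O[Si](C)(C)C(C)(C)C)c1 | intermediate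
12 | 1-[6-{[3,4-bis(tert-butyldimethylsilyloxy)phenyl]methoxy}-2-(tert-butyldimethylsilyloxy)-3-[(1E,3S)-3,7-dimethylocta-1,6-dien-1-yl]-4-(triisopropylsilyloxy)phenyl]ethan-1-one | CC(=O)c1c(O[Si](C)(C)C(C)(C)C)c(/C=C/[C@@H](C)CCC=C(C)C)c(O[Si](C(C)C)(C(C)C)C(C)C)cc1OCc1ccc(O[Si](C)(C)C(C)(C)C)c(O[Si](C)(C)C(C)(C)C)c1 | intermediate
13 | 1-[6-{[3,4-bis(tert-butyldimethylsilyloxy)phenyl]methoxy}-2-(tert-butyldimethylsilyloxy)-3-[(1E,3S)-3,7-dimethylocta-1,6-dien-1-yl]-4-(triisopropylsilyloxy)phenyl]-4,4,4-trifluorobutane-1,3-dione (not isolated) | O=C(CC(=O)C(F)(F)F)c1c(O[Si](C)(C)C(C)(C)C)c(/C=C/[C@@H](C)CCC=C(C)C)c(O[Si](C(C)C)(C(C)C)C(C)C)cc1OCc1ccc(O[Si](C)(C)C(C)(C)C)c(O[Si](C)(C)C(C)(C)C)c1 | intermediate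
14 | 1-[6-{[3,4-bis(tert-butyldimethylsilyloxy)phenyl]methoxy}-2-(tert-butyldimethylsilyloxy)-3-[(1E,3S)-3,7-dimethylocta-1,6-dien-1-yl]-4-(triisopropylsilyloxy)phenyl]-2-diazoethan-1-one | [N-]=[N+]=CC(=O)c1c(O[Si](C)(C)C(C)(C)C)c(/C=C/[C@@H](C)CCC=C(C)C)c(O[Si](C(C)C)(C(C)C)C(C)C)cc1OCc1ccc(O[Si](C)(C)C(C)(C)C)c(O[Si](C)(C)C(C)(C)C)c1 | intermediate
15 | (2S)-2-[3,4-bis(tert-butyldimethylsilyloxy)phenyl]-5-(tert-butyldimethylsilyloxy)-6-[(1E,3S)-3,7-dimethylocta-1,6-dien-1-yl]-7-(triisopropylsilyloxy)chroman-4-one | CC(C)=CCC[C@H](C)/C=C/c1c(O[Si](C(C)C)(C(C)C)C(C)C)cc2c(c1O[Si](C)(C)C(C)(C)C)C(=O)C[C@@H](c1ccc(O[Si](C)(C)C(C)(C)C)c(O[Si](C)(C)C(C)(C)C)c1)O2 | intermediate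
16 | (2S)-2-(3,4-dihydroxyphenyl)-6-[(1E,3S)-3,7-dimethylocta-1,6-dien-1-yl]-5,7-dihydroxychroman-4-one | CC(C)=CCC[C@H](C)/C=C/c1c(O)cc2c(c1O)C(=O)C[C@@H](c1ccc(O)c(O)c1)O2 | target

**Totals**

Total step count: 11.
Longest linear sequence: 9 steps (1 → 2 → 3 → 9 → 10 → 11 → 12 → 14 → 15 → 16, that is steps 1, 2 and 5–11).

**Steps most likely to fail, with fallbacks**

Step 10. The chiral catalyst may discriminate poorly between the two diastereotopic benzylic hydrogens, so that ring C closes with low selectivity at C2. This becomes more likely if a less selective catalyst has to be chosen to suppress oxonium-ylide formation at O1. The fallback separates stereocontrol from ring closure. Setting out from 14, an achiral catalyst chosen for chemoselectivity alone (Rh2(OAc)4, CH2Cl2, rt, slow addition) should give the C2-epimeric mixture of (2RS)-2-[3,4-bis(tert-butyldimethylsilyloxy)phenyl]-5-(tert-butyldimethylsilyloxy)-6-[(1E,3S)-3,7-dimethylocta-1,6-dien-1-yl]-7-(triisopropylsilyloxy)chroman-4-one F1. Asymmetric transfer hydrogenation under kinetic-resolution conditions (RuCl[(R,R)-TsDPEN](p-cymene), HCO2H/Et3N, EtOAc, rt, stopped near half conversion) is then expected, by analogy with chroman-4-ones and flavanones, to reduce the (2R)-epimer faster. This would give the cis alcohol (2R,4R)-2-[3,4-bis(tert-butyldimethylsilyloxy)phenyl]-5-(tert-butyldimethylsilyloxy)-6-[(1E,3S)-3,7-dimethylocta-1,6-dien-1-yl]-7-(triisopropylsilyloxy)chroman-4-ol F2, which is removed by chromatography. The unreduced (2S)-ketone is 15, where the route resumes.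

Step 3. β-Hydride elimination may be unselective, and palladium hydride may walk along the chain; this would give allylboronate and isomerised alkenes and could erode the allylic stereocentre. The fallback fixes position and geometry through an alkyne. Setting out from 4, Tsuji–Wacker oxidation of the monosubstituted alkene (PdCl2, CuCl, O2, DMF/H2O, rt) should give (S)-3,7-dimethyloct-6-en-2-one F3. Kinetic deprotonation at the methyl group and O-phosphorylation (LiN(iPr)2, THF, −78 °C; ClP(O)(OEt)2) should give diethyl (S)-3,7-dimethylocta-1,6-dien-2-yl phosphate F4. Elimination with further LiN(iPr)2 (−78 °C → rt) should give (S)-3,7-dimethyloct-6-en-1-yne F5. Hydroboration with pinacolborane catalysed by Cp2Zr(H)Cl (Et3N, 60 °C) should then add syn and anti-Markovnikov to the alkyne only, returning to the route at 6.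

Step 6. Site control in the iodination may be lost, with attack para to the free hydroxyl or on the silylated catechol ring. The fallback installs the iodine and the side chain before ring B is present. Setting out from 8, mono-iodination of the symmetric diol (NIS, 1.0 equiv, DMF, 0 °C) should give 1-[2,6-dihydroxy-3-iodo-4-(triisopropylsilyloxy)phenyl]ethan-1-one F6. Suzuki–Miyaura coupling with 6 (Pd(OAc)2, SPhos, K3PO4, THF/H2O, 50 °C) should give 1-{3-[(1E,3S)-3,7-dimethylocta-1,6-dien-1-yl]-2,6-dihydroxy-4-(triisopropylsilyloxy)phenyl}ethan-1-one F7. Mitsunobu etherification with 3 (PPh3, DIAD, THF) is expected to take the less hindered hydroxyl, remote from the alkenyl group, and so returns to the route at 11.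

Further compounds
F1 | step 10 | (2RS)-2-[3,4-bis(tert-butyldimethylsilyloxy)phenyl]-5-(tert-butyldimethylsilyloxy)-6-[(1E,3S)-3,7-dimethylocta-1,6-dien-1-yl]-7-(triisopropylsilyloxy)chroman-4-one (mixture of C2 epimers) | CC(C)=CCC[C@H](C)/C=C/c1c(O[Si](C(C)C)(C(C)C)C(C)C)cc2c(c1O[Si](C)(C)C(C)(C)C)C(=O)CC(c1ccc(O[Si](C)(C)C(C)(C)C)c(O[Si](C)(C)C(C)(C)C)c1)O2
F2 | step 10 | (2R,4R)-2-[3,4-bis(tert-butyldimethylsilyloxy)phenyl]-5-(tert-butyldimethylsilyloxy)-6-[(1E,3S)-3,7-dimethylocta-1,6-dien-1-yl]-7-(triisopropylsilyloxy)chroman-4-ol | CC(C)=CCC[C@H](C)/C=C/c1c(O[Si](C(C)C)(C(C)C)C(C)C)cc2c(c1O[Si](C)(C)C(C)(C)C)[C@H](O)C[C@H](c1ccc(O[Si](C)(C)C(C)(C)C)c(O[Si](C)(C)C(C)(C)C)c1)O2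
F3 | step 3 | (S)-3,7-dimethyloct-6-en-2-one | CC(C)=CCC[C@H](C)C(C)=O
F4 | step 3 | diethyl (S)-3,7-dimethylocta-1,6-dien-2-yl phosphate | CC(C)=CCC[C@H](C)C(=C)OP(=O)(OCC)OCC
F5 | step 3 | (S)-3,7-dimethyloct-6-en-1-yne | CC(C)=CCC[C@H](C)C#C
F6 | step 6 | 1-[2,6-dihydroxy-3-iodo-4-(triisopropylsilyloxy)phenyl]ethan-1-one | CC(=O)c1c(O)cc(O[Si](C(C)C)(C(C)C)C(C)C)c(I)c1O
F7 | step 6 | 1-{3-[(1E,3S)-3,7-dimethylocta-1,6-dien-1-yl]-2,6-dihydroxy-4-(triisopropylsilyloxy)phenyl}ethan-1-one | CC(=O)c1c(O)cc(O[Si](C(C)C)(C(C)C)C(C)C)c(/C=C/[C@@H](C)CCC=C(C)C)c1O
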